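**Plan**

Guaianolide numbering is used; unprimed for the half with the cross-conjugated cyclopentadienone, primed for the spiro half.
Retrosynthesis: shifting the C1=C2 enone back to C1=C10 and a retro-Diels–Alder cut of C2–C4' and C14–C15' gives an 11S 3-oxo-1,4(15),10(14)-triene (diene) and an 11R 3-oxo-4(15),10(14)-diene (dienophile), both traced to one 13-nor lactone.
In that lactone the ring carbons C3–C4–C5, with the exocyclic C15 on C4, are a trimethylenemethane unit, C1–C2 is its two-carbon acceptor and C6–C10 of the seven-membered ring is the tether; cutting C1–C5 and C2–C3 therefore opens the five- and the seven-membered ring at once to a γ-lactone with a 2-(silylmethyl)allyl carbonate arm and a vinyl sulfone arm.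
Forward: butenolide → trans-4,5-disubstituted lactone → vinyl sulfone arm → allyl carbonate arm → (3+2) cycloaddition (rings of five and seven) → C10 methylene → C11 methyl → C3 oxygen → Saegusa oxidation, Diels–Alder union (cyclohexene and spiro centre) and enone shift.
Stereochemistry: C6 from the chiral pool, C7 by anti conjugate addition, C5 by the lactone-templated cycloaddition, C1 by kinetic protonation on the convex face, C11 by enolate methylation (11R) or equilibration (11S), C4' by attack on the convex face of the dienophile, C10 by protonation anti to C5'.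

Key step: step 11

Remark: the carbinol centres made in steps 4 and 9 and the C1 and C2 centres made in step 11 are expected as mixtures, are erased in steps 11, 12, 14 and 15, and are left open in the SMILES.

**Route**

Step 1
Reactants: 1 (S)-5-(hydroxymethyl)furan-2(5H)-one
Product: 2 (S)-5-{[(tert-butyldimethylsilyl)oxy]methyl}furan-2(5H)-one
Conditions: TBSCl, imidazole, CH2Cl2, 0 °C to rt
Reagents that add atoms: tert-butyldimethylsilyl chloride, CC(C)(C)[Si](C)(C)Cl
Why: Imidazole-mediated silylation of the primary alcohol should proceed without touching the stereocentre and installs the bulky group that shields one face of the butenolide.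

Step 2
Reactants: 2 (S)-5-{[(tert-butyldimethylsilyl)oxy]methyl}furan-2(5H)-one; 3 but-3-en-1-ylmagnesium bromide
Product: 4 (4S,5S)-4-(but-3-en-1-yl)-5-{[(tert-butyldimethylsilyl)oxy]methyl}dihydrofuran-2(3H)-one (4,5-trans)
Conditions: CuBr·SMe2 (cat.), THF, −78 °C; aq. NH4Cl
Reagents that add atoms: none
Why: Copper-catalysed conjugate addition of the Grignard reagent to the butenolide should occur anti to the silyloxymethyl group, which sets the trans relationship of the future C6 and C7.

Step 3
Reactants: 4 (4S,5S)-4-(but-3-en-1-yl)-5-{[(tert-butyldimethylsilyl)oxy]methyl}dihydrofuran-2(3H)-one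
Product: 5 3-[(2S,3S)-2-{[(tert-butyldimethylsilyl)oxy]methyl}-5-oxotetrahydrofuran-3-yl]propanal
Conditions: OsO4 (cat.), NaIO4, 2,6-lutidine, dioxane–H2O, rt
Reagents that add atoms: sodium periodate, [Na+].[O-]I(=O)(=O)=O
Why: Lemieux–Johnson cleavage of the terminal alkene should give the aldehyde (future C10) while lactone and silyl ether are inert.

Step 4
Reactants: 5 3-[(2S,3S)-2-{[(tert-butyldimethylsilyl)oxy]methyl}-5-oxotetrahydrofuran-3-yl]propanal; 6 vinylmagnesium bromide
Product: 7 (4S,5S)-5-{[(tert-butyldimethylsilyl)oxy]methyl}-4-(3-hydroxypent-4-en-1-yl)dihydrofuran-2(3H)-one (both carbinol epimers)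
Conditions: THF, −78 °C; aq. NH4Cl
Reagents that add atoms: none
Why: Grignard 1,2-addition to the aldehyde is much faster than attack on the lactone at low temperature; the new carbinol centre is not controlled because it is later oxidised.

Step 5
Reactants: 7 (4S,5S)-5-{[(tert-butyldimethylsilyl)oxy]methyl}-4-(3-hydroxypent-4-en-1-yl)dihydrofuran-2(3H)-one; 8 phenyl vinyl sulfone
Product: 9 (4S,5S)-5-{[(tert-butyldimethylsilyl)oxy]methyl}-4-[(E)-3-hydroxy-5-(phenylsulfonyl)pent-4-en-1-yl]dihydrofuran-2(3H)-one
Conditions: second-generation Hoveyda–Grubbs catalyst (cat.), CH2Cl2, 40 °C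
Reagents that add atoms: none
Why: Olefin cross-metathesis of a terminal allylic alcohol with an electron-poor vinyl sulfone that does not homodimerise should give the (E)-γ-hydroxy vinyl sulfone selectively.

Step 6
Reactants: 9 (4S,5S)-5-{[(tert-butyldimethylsilyl)oxy]methyl}-4-[(E)-3-hydroxy-5-(phenylsulfonyl)pent-4-en-1-yl]dihydrofuran-2(3H)-one
Product: 10 (4S,5S)-5-{[(tert-butyldimethylsilyl)oxy]methyl}-4-[(E)-3-[(tert-butyldiphenylsilyl)oxy]-5-(phenylsulfonyl)pent-4-en-1-yl]dihydrofuran-2(3H)-one
Conditions: TBDPSCl, imidazole, DMF, rt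
Reagents that add atoms: tert-butyldiphenylsilyl chloride, CC(C)(C)[Si](Cl)(c1ccccc1)c1ccccc1
Why: Silylation gives an acid-stable ether that, unlike an allylic ester, cannot be ionised by palladium in step 11.

Step 7
Reactants: 10 (4S,5S)-5-{[(tert-butyldimethylsilyl)oxy]methyl}-4-[(E)-3-[(tert-butyldiphenylsilyl)oxy]-5-(phenylsulfonyl)pent-4-en-1-yl]dihydrofuran-2(3H)-one
Product: 11 (4S,5S)-4-[(E)-3-[(tert-butyldiphenylsilyl)oxy]-5-(phenylsulfonyl)pent-4-en-1-yl]-5-(hydroxymethyl)dihydrofuran-2(3H)-one
Conditions: PPTS, MeOH, rt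
Reagents that add atoms: none
Why: Acid-catalysed methanolysis should remove the primary TBS ether selectively because the secondary TBDPS ether is far more stable to acid.

Step 8
Reactants: 11 (4S,5S)-4-[(E)-3-[(tert-butyldiphenylsilyl)oxy]-5-(phenylsulfonyl)pent-4-en-1-yl]-5-(hydroxymethyl)dihydrofuran-2(3H)-one
Product: 12 (2S,3S)-3-[(E)-3-[(tert-butyldiphenylsilyl)oxy]-5-(phenylsulfonyl)pent-4-en-1-yl]-5-oxotetrahydrofuran-2-carbaldehyde
Conditions: Dess–Martin periodinane, CH2Cl2, 0 °C to rt
Reagents that add atoms: none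
Why: Dess–Martin oxidation gives the α-alkoxy aldehyde (future C5) under non-basic conditions that should not epimerise C6; it is used crude.

Step 9
Reactants: 12 (2S,3S)-3-[(E)-3-[(tert-butyldiphenylsilyl)oxy]-5-(phenylsulfonyl)pent-4-en-1-yl]-5-oxotetrahydrofuran-2-carbaldehyde; 13 2-bromo-3-(trimethylsilyl)prop-1-ene
Product: 14 (4S,5S)-4-[(E)-3-[(tert-butyldiphenylsilyl)oxy]-5-(phenylsulfonyl)pent-4-en-1-yl]-5-{1-hydroxy-2-[(trimethylsilyl)methyl]prop-2-en-1-yl}dihydrofuran-2(3H)-one (both carbinol epimers)
Conditions: CrCl2, NiCl2 (cat.), DMF, rt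
Reagents that add atoms: none
Why: The Nozaki–Hiyama–Kishi reaction adds the alkenylchromium reagent to the aldehyde only, leaving lactone and vinyl sulfone alone; the carbinol configuration is irrelevant because this carbon is ionised in step 11.

Step 10
Reactants: 14 (4S,5S)-4-[(E)-3-[(tert-butyldiphenylsilyl)oxy]-5-(phenylsulfonyl)pent-4-en-1-yl]-5-{1-hydroxy-2-[(trimethylsilyl)methyl]prop-2-en-1-yl}dihydrofuran-2(3H)-one
Product: 15 methyl carbonate of 14 at the allylic hydroxyl group
Conditions: ClCO2Me, pyridine, DMAP (cat.), CH2Cl2, 0 °C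
Reagents that add atoms: methyl chloroformate, COC(=O)Cl
Why: Acylation gives the allylic carbonate, which ionises readily and releases the methoxide needed for desilylation, so no base has to be added in step 11.

Step 11
Reactants: 15 methyl carbonate of 14 at the allylic hydroxyl group
Product: 16 2-(phenylsulfonyl)-10-[(tert-butyldiphenylsilyl)oxy]-13,14-dinorguai-4(15)-en-12,6α-olide (5αH,6βH,7αH; mixture at C1, C2 and C10)
Conditions: Pd(OAc)2 (cat.), P(OiPr)3, THF, reflux, high dilution
Reagents that add atoms: none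
Why: Zerovalent palladium ionises the allylic carbonate, the methoxide set free removes the silyl group, and the zwitterionic trimethylenemethane–palladium complex adds through its substituted terminus C5 to the β-carbon C1 of the vinyl sulfone, after which the sulfonyl carbanion at C2 alkylates the CH2 terminus C3 of the π-allylpalladium unit on the face away from the metal, so the C1–C5 and C2–C3 bonds arise in one catalytic event. The closest known reaction type is the palladium-catalysed intramolecular trimethylenemethane (3+2) cycloaddition of 2-(silylmethyl)allyl carbonates onto tethered vinyl sulfones, which gives bicyclo[5.3.0]decanes. The seven-membered ring closes by a 7-exo-trig conjugate addition and the five-membered ring by an intramolecular allylic alkylation in which both attacked allyl carbons end up in the ring (endo with respect to the allyl unit, feasible for an η3-allyl electrophile). The only new centre that must be right is C5: in a chair-like seven-membered transition state templated by the trans-fused lactone the bulky allylpalladium unit should sit pseudo-equatorial and anti to the C6–O bond, which places H5 anti to H6 as in the target, while C1, C2 and C10 may form as mixtures (an all-equatorial transition state would give the trans ring fusion) because they are removed or reset in steps 12, 14 and 15. The step needs ring closure to outrun oligomerisation and loss of the β-acyloxy group from the allyl anion; high dilution, the strongly accepting vinyl sulfone and the base-free carbonate conditions are meant to secure this.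

Step 12
Reactants: 16 2-(phenylsulfonyl)-10-[(tert-butyldiphenylsilyl)oxy]-13,14-dinorguai-4(15)-en-12,6α-olide
Product: 17 10-[(tert-butyldiphenylsilyl)oxy]-13,14-dinorguai-4(15)-en-12,6α-olide (mixture at C1 and C10)
Conditions: Na(Hg), Na2HPO4, MeOH–THF, −20 °C
Reagents that add atoms: none
Why: Reductive desulfonylation by electron transfer from sodium amalgam cleaves the C2–S bond and methanol protonates the carbanion, so the activating group leaves as sulfinate while the buffer protects the lactone.

Step 13
Reactants: 17 10-[(tert-butyldiphenylsilyl)oxy]-13,14-dinorguai-4(15)-en-12,6α-olide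
Product: 18 10-hydroxy-13,14-dinorguai-4(15)-en-12,6α-olide (mixture at C1 and C10)
Conditions: Bu4NF, THF, rt
Reagents that add atoms: none
Why: Fluoride cleaves the secondary silyl ether; no other group in the molecule is fluoride-labile.

Step 14
Reactants: 18 10-hydroxy-13,14-dinorguai-4(15)-en-12,6α-olide
Product: 19 10-oxo-13,14-dinorguai-4(15)-en-12,6α-olide (C1 epimers)
Conditions: Dess–Martin periodinane, CH2Cl2, rt
Reagents that add atoms: none
Why: Dess–Martin oxidation gives the C10 ketone and erases the C10 centre under conditions that leave the exocyclic alkene in place.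

Step 15
Reactants: 19 10-oxo-13,14-dinorguai-4(15)-en-12,6α-olide (C1 epimers)
Product: 21 cis-fused 10-oxo-13,14-dinorguai-4(15)-en-12,6α-olide (1αH 5αH), via trimethylsilyl enol ether 20 (not isolated)
Conditions: TMSOTf, Et3N, CH2Cl2, 0 °C to rt; then Bu4NF, AcOH, THF, −78 °C
Reagents that add atoms: none
Why: Equilibrating silylation should give the more substituted C1=C10 silyl enol ether from either C1 epimer, and fluoride-triggered protonation at low temperature should deliver the proton to C1 on the convex α-face (the face of H5, away from C6 and the lactone), giving the cis ring fusion under kinetic control (stereoconvergent enolisation and kinetic protonation).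

Step 16
Reactants: 21 cis-fused 10-oxo-13,14-dinorguai-4(15)-en-12,6α-olide
Product: 22 (1αH,5αH,6βH,7αH)-13-norguaia-4(15),10(14)-dien-12,6α-olide
Conditions: Zn, CH2Br2, TiCl4, THF–CH2Cl2, 0 °C to rt
Reagents that add atoms: dibromomethane, BrCBr
Why: Lombardo methylenation converts the ketone into the C10=C14 exocyclic alkene under non-basic conditions, so the kinetically set C1 centre next to the carbonyl should not epimerise and the lactone is untouched.

Step 17
Reactants: 22 (1αH,5αH,6βH,7αH)-13-norguaia-4(15),10(14)-dien-12,6α-olide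
Product: 23 (11R)-guaia-4(15),10(14)-dien-12,6α-olide (11αH, methyl β)
Conditions: LiN(iPr)2, THF, −78 °C; MeI, −78 °C
Reagents that add atoms: iodomethane, CI
Why: Alkylation of the lithium enolate of the trans-fused γ-lactone; the electrophile should enter anti to the pseudo-axial H7 (β-face), giving the 11β-methyl (11R) epimer of the dienophile half under kinetic control.

Step 18
Reactants: 23 (11R)-guaia-4(15),10(14)-dien-12,6α-olide
Product: 24 (11R)-3α-hydroxyguaia-4(15),10(14)-dien-12,6α-olide
Conditions: SeO2 (cat.), t-BuOOH, CH2Cl2, rt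
Reagents that add atoms: tert-butyl hydroperoxide, CC(C)(C)OO
Why: SeO2-catalysed allylic hydroxylation (ene reaction, then [2,3]-sigmatropic shift) is expected at C3, the unhindered allylic CH2 of the cyclopentane exocyclic alkene, with oxygen delivered on the convex α-face as in closely related 4(15),10(14)-guaiadienolides; the carbinol configuration is not needed.

Step 19
Reactants: 24 (11R)-3α-hydroxyguaia-4(15),10(14)-dien-12,6α-olide
Product: 25 (11R)-3-oxoguaia-4(15),10(14)-dien-12,6α-olide (dienophile)
Conditions: Dess–Martin periodinane, CH2Cl2, 0 °C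
Reagents that add atoms: none
Why: Dess–Martin oxidation of the allylic alcohol gives the α-methylene cyclopentanone under neutral conditions that leave the kinetically set C11 centre alone; the enone is used promptly.

Step 20
Reactants: 24 (11R)-3α-hydroxyguaia-4(15),10(14)-dien-12,6α-olide
Product: 26 (11S)-3α-hydroxyguaia-4(15),10(14)-dien-12,6α-olide (11βH, methyl α)
Conditions: KOt-Bu, t-BuOH–THF, rt; AcOH
Reagents that add atoms: none
Why: Reversible enolisation of the lactone with alkoxide base should equilibrate C11 to the more stable epimer, in which the methyl group is α and trans to C8 (11S), the configuration of the diene half; the allylic alcohol is inert to the base.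

Step 21
Reactants: 26 (11S)-3α-hydroxyguaia-4(15),10(14)-dien-12,6α-olide
Product: 27 (11S)-3-oxoguaia-4(15),10(14)-dien-12,6α-olide
Conditions: Dess–Martin periodinane, CH2Cl2, 0 °C
Reagents that add atoms: none
Why: Same neutral oxidation of the allylic alcohol as in step 19, giving the ketone that is the precursor of the diene.

Step 22
Reactants: 27 (11S)-3-oxoguaia-4(15),10(14)-dien-12,6α-olide; 25 (11R)-3-oxoguaia-4(15),10(14)-dien-12,6α-olide (in excess)
Product: 31 target dimer CNP0240988.1, via silyl dienol ether 28 (not isolated), via trienone 29 (not isolated), via Diels–Alder adduct 30 (not isolated)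
Conditions: TMSOTf, Et3N, CH2Cl2, 0 °C; then Pd(OAc)2, MeCN, rt, in the presence of 25; then Et3N, rt
Reagents that add atoms: none
Why: Silylation can enolise 27 only toward C2, and Saegusa–Ito oxidation then gives the cross-conjugated trienone, whose C2=C1–C10=C14 diene should add to the exocyclic enone of 25 with ortho regiochemistry (C14 to C15', C2 to C4') on the convex α-face of 25, setting the spiro centre C4'; amine-mediated dienolisation then moves the alkene from C1=C10 into conjugation at C1=C2, with protonation at C10 on the face anti to C5'.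

**Compound list**

1 | (S)-5-(hydroxymethyl)furan-2(5H)-one | O=C1C=C[C@@H](CO)O1 | starting material
2 | (S)-5-{[(tert-butyldimethylsilyl)oxy]methyl}furan-2(5H)-one | O=C1C=C[C@@H](CO[Si](C)(C)C(C)(C)C)O1 | intermediate
3 | but-3-en-1-ylmagnesium bromide | C=CCC[Mg]Br | starting material
4 | (4S,5S)-4-(but-3-en-1-yl)-5-{[(tert-butyldimethylsilyl)oxy]methyl}dihydrofuran-2(3H)-one | C=CCC[C@@H]1[C@H](OC(=O)C1)CO[Si](C)(C)C(C)(C)C | intermediate
5 | 3-[(2S,3S)-2-{[(tert-butyldimethylsilyl)oxy]methyl}-5-oxotetrahydrofuran-3-yl]propanal | O=CCC[C@@H]1[C@H](OC(=O)C1)CO[Si](C)(C)C(C)(C)C | intermediate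
6 | vinylmagnesium bromide | C=C[Mg]Br | starting material
7 | (4S,5S)-5-{[(tert-butyldimethylsilyl)oxy]methyl}-4-(3-hydroxypent-4-en-1-yl)dihydrofuran-2(3H)-one, carbinol epimers | C=CC(O)CC[C@@H]1[C@H](OC(=O)C1)CO[Si](C)(C)C(C)(C)C | intermediate
8 | phenyl vinyl sulfone | C=CS(=O)(=O)c1ccccc1 | starting material
9 | (4S,5S)-5-{[(tert-butyldimethylsilyl)oxy]methyl}-4-[(E)-3-hydroxy-5-(phenylsulfonyl)pent-4-en-1-yl]dihydrofuran-2(3H)-one | O=S(=O)(c1ccccc1)/C=C/C(O)CC[C@@H]2[C@H](OC(=O)C2)CO[Si](C)(C)C(C)(C)C | intermediate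
10 | (4S,5S)-5-{[(tert-butyldimethylsilyl)oxy]methyl}-4-[(E)-3-[(tert-butyldiphenylsilyl)oxy]-5-(phenylsulfonyl)pent-4-en-1-yl]dihydrofuran-2(3H)-one | O=S(=O)(c1ccccc1)/C=C/C(O[Si](c2ccccc2)(c3ccccc3)C(C)(C)C)CC[C@@H]4[C@H](OC(=O)C4)CO[Si](C)(C)C(C)(C)C | intermediate
11 | (4S,5S)-4-[(E)-3-[(tert-butyldiphenylsilyl)oxy]-5-(phenylsulfonyl)pent-4-en-1-yl]-5-(hydroxymethyl)dihydrofuran-2(3H)-one | O=S(=O)(c1ccccc1)/C=C/C(O[Si](c2ccccc2)(c3ccccc3)C(C)(C)C)CC[C@@H]4[C@H](OC(=O)C4)CO | intermediate
12 | (2S,3S)-3-[(E)-3-[(tert-butyldiphenylsilyl)oxy]-5-(phenylsulfonyl)pent-4-en-1-yl]-5-oxotetrahydrofuran-2-carbaldehyde | O=S(=O)(c1ccccc1)/C=C/C(O[Si](c2ccccc2)(c3ccccc3)C(C)(C)C)CC[C@@H]4[C@H](OC(=O)C4)C=O | intermediate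
13 | 2-bromo-3-(trimethylsilyl)prop-1-ene | C=C(Br)C[Si](C)(C)C | starting material
14 | (4S,5S)-4-[(E)-3-[(tert-butyldiphenylsilyl)oxy]-5-(phenylsulfonyl)pent-4-en-1-yl]-5-{1-hydroxy-2-[(trimethylsilyl)methyl]prop-2-en-1-yl}dihydrofuran-2(3H)-one, carbinol epimers | O=S(=O)(c1ccccc1)/C=C/C(O[Si](c2ccccc2)(c3ccccc3)C(C)(C)C)CC[C@@H]4[C@H](OC(=O)C4)C(O)C(=C)C[Si](C)(C)C | intermediate
15 | methyl carbonate of 14 at the allylic hydroxyl group | O=S(=O)(c1ccccc1)/C=C/C(O[Si](c2ccccc2)(c3ccccc3)C(C)(C)C)CC[C@@H]4[C@H](OC(=O)C4)C(OC(=O)OC)C(=C)C[Si](C)(C)C | intermediate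
16 | 2-(phenylsulfonyl)-10-[(tert-butyldiphenylsilyl)oxy]-13,14-dinorguai-4(15)-en-12,6α-olide (5αH,6βH,7αH; mixture at C1, C2, C10) | C=C1CC(S(=O)(=O)c4ccccc4)C2C(O[Si](c5ccccc5)(c6ccccc6)C(C)(C)C)CC[C@@H]3[C@H](OC(=O)C3)[C@H]21 | intermediate
17 | 10-[(tert-butyldiphenylsilyl)oxy]-13,14-dinorguai-4(15)-en-12,6α-olide (mixture at C1, C10) | C=C1CCC2C(O[Si](c5ccccc5)(c6ccccc6)C(C)(C)C)CC[C@@H]3[C@H](OC(=O)C3)[C@H]21 | intermediate
18 | 10-hydroxy-13,14-dinorguai-4(15)-en-12,6α-olide (mixture at C1, C10) | C=C1CCC2C(O)CC[C@@H]3[C@H](OC(=O)C3)[C@H]21 | intermediate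
19 | 10-oxo-13,14-dinorguai-4(15)-en-12,6α-olide (C1 epimers) | C=C1CCC2C(=O)CC[C@@H]3[C@H](OC(=O)C3)[C@H]21 | intermediate
20 | 10-(trimethylsilyloxy)-13,14-dinorguaia-1(10),4(15)-dien-12,6α-olide | C=C1CCC2=C(O[Si](C)(C)C)CC[C@@H]3[C@H](OC(=O)C3)[C@H]21 | intermediate
21 | (1αH,5αH)-10-oxo-13,14-dinorguai-4(15)-en-12,6α-olide (cis-fused) | C=C1CC[C@H]2C(=O)CC[C@@H]3[C@H](OC(=O)C3)[C@H]21 | intermediate
22 | (1αH,5αH,6βH,7αH)-13-norguaia-4(15),10(14)-dien-12,6α-olide | C=C1CC[C@H]2C(=C)CC[C@@H]3[C@H](OC(=O)C3)[C@H]21 | intermediate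
23 | (11R)-guaia-4(15),10(14)-dien-12,6α-olide (11αH) | C=C1CC[C@H]2C(=C)CC[C@@H]3[C@H](OC(=O)[C@@H]3C)[C@H]21 | intermediate
24 | (11R)-3α-hydroxyguaia-4(15),10(14)-dien-12,6α-olide | C=C1[C@H](O)C[C@H]2C(=C)CC[C@@H]3[C@H](OC(=O)[C@@H]3C)[C@H]21 | intermediate
25 | (11R)-3-oxoguaia-4(15),10(14)-dien-12,6α-olide | C=C1C(=O)C[C@H]2C(=C)CC[C@@H]3[C@H](OC(=O)[C@@H]3C)[C@H]21 | intermediate
26 | (11S)-3α-hydroxyguaia-4(15),10(14)-dien-12,6α-olide | C=C1[C@H](O)C[C@H]2C(=C)CC[C@@H]3[C@H](OC(=O)[C@H]3C)[C@H]21 | intermediate
27 | (11S)-3-oxoguaia-4(15),10(14)-dien-12,6α-olide | C=C1C(=O)C[C@H]2C(=C)CC[C@@H]3[C@H](OC(=O)[C@H]3C)[C@H]21 | intermediate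
28 | (11S)-3-(trimethylsilyloxy)guaia-2,4(15),10(14)-trien-12,6α-olide | C=C1C(O[Si](C)(C)C)=C[C@H]2C(=C)CC[C@@H]3[C@H](OC(=O)[C@H]3C)[C@H]21 | intermediate
29 | (11S)-3-oxoguaia-1,4(15),10(14)-trien-12,6α-olide | C=C1C(=O)C=C2C(=C)CC[C@@H]3[C@H](OC(=O)[C@H]3C)[C@H]21 | intermediate
30 | Diels–Alder adduct with C2–C4' and C14–C15' bonds, C1=C10 alkene and H at C2 (C2 configuration open) | C=C1C(=O)C2C3=C(CC[C@@H]4[C@H](OC(=O)[C@H]4C)[C@@H]13)CC[C@]21C(=O)C[C@H]2C(=C)CC[C@@H]3[C@H](OC(=O)[C@@H]3C)[C@H]21 | intermediate
31 | target dimer CNP0240988.1 | C=C1C(=O)C2=C3[C@@H](CC[C@@H]4[C@H](OC(=O)[C@H]4C)[C@@H]13)CC[C@]21C(=O)C[C@H]2C(=C)CC[C@@H]3[C@H](OC(=O)[C@@H]3C)[C@H]21 | target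

**Count and risks**

Total step count: 22. Longest linear sequence: 21 steps (steps 1–18, then 20, 21 and 22).

Step 11. What may go wrong: the zwitterionic allylpalladium species may lose the β-acyloxy group of the lactone or oligomerise before the seven-membered ring closes, or add with the wrong facial sense at C5. The fallback makes the three-carbon unit by C–C activation of a strained ring instead of ionisation and desilylation. It sets out from 12: Wittig reaction with cyclopropylidenetriphenylphosphorane (from cyclopropyltriphenylphosphonium bromide and KN(SiMe3)2, THF) should give (4S,5S)-4-[(E)-3-[(tert-butyldiphenylsilyl)oxy]-5-(phenylsulfonyl)pent-4-en-1-yl]-5-(cyclopropylidenemethyl)dihydrofuran-2(3H)-one F1. Heating F1 with Pd2(dba)3 and P(OiPr)3 in dioxane lets zerovalent palladium insert into the distal cyclopropane bond; the neutral palladacycle then adds across the vinyl sulfone (known intramolecular (3+2) cycloaddition of alkylidenecyclopropanes) and forms the same C1–C5 and C2–C3 bonds. It comes back to the route at 16.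

Step 15. What may go wrong: protonation of the enol ether may show poor facial selectivity, or the kinetically formed cis-fused ketone may re-equilibrate before methylenation. The fallback sets C1 in an irreversible step that also makes the exocyclic alkene. It sets out from 19 through 20: PhNTf2 and CsF should convert the silyl enol ether into 10-(trifluoromethylsulfonyloxy)-13,14-dinorguaia-1(10),4(15)-dien-12,6α-olide F2. Kumada coupling with Me3SiCH2MgCl and Pd(PPh3)4 should then give the allylsilane 14-(trimethylsilyl)-13-norguaia-1(10),4(15)-dien-12,6α-olide F3. Protodesilylation with CF3CO2H in CH2Cl2 at −78 °C delivers the proton to C1 on the convex face in an anti SE2' process and forms C10=C14 at once. It comes back to the route at 22, which has no epimerisable centre at C1.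

Step 22. What may go wrong: the transient trienone may dimerise with itself or decompose on palladium before it is captured by 25, and capture may be incomplete. The fallback unveils the diene without metal and at low temperature. It sets out from 27: LiN(SiMe3)2 and PhSeCl in THF at −78 °C should give (11S)-3-oxo-2-(phenylselanyl)guaia-4(15),10(14)-dien-12,6α-olide F4, with selenium on the convex face and thus syn to H1. Oxidation with NaIO4 at 0 °C in the presence of excess 25 gives the selenoxide F5, whose syn elimination releases the trienone. It comes back to the route at 29, which adds to 25 and is isomerised with Et3N as in step 22.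

**Further compounds**

F1 | step 11 | (4S,5S)-4-[(E)-3-[(tert-butyldiphenylsilyl)oxy]-5-(phenylsulfonyl)pent-4-en-1-yl]-5-(cyclopropylidenemethyl)dihydrofuran-2(3H)-one | O=S(=O)(c1ccccc1)/C=C/C(O[Si](c2ccccc2)(c3ccccc3)C(C)(C)C)CC[C@@H]4[C@H](OC(=O)C4)C=C5CC5
F2 | step 15 | 10-(trifluoromethylsulfonyloxy)-13,14-dinorguaia-1(10),4(15)-dien-12,6α-olide | C=C1CCC2=C(OS(=O)(=O)C(F)(F)F)CC[C@@H]3[C@H](OC(=O)C3)[C@H]21
F3 | step 15 | 14-(trimethylsilyl)-13-norguaia-1(10),4(15)-dien-12,6α-olide | C=C1CCC2=C(C[Si](C)(C)C)CC[C@@H]3[C@H](OC(=O)C3)[C@H]21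
F4 | step 22 | (11S)-3-oxo-2-(phenylselanyl)guaia-4(15),10(14)-dien-12,6α-olide | C=C1C(=O)C([Se]c4ccccc4)[C@H]2C(=C)CC[C@@H]3[C@H](OC(=O)[C@H]3C)[C@H]21
F5 | step 22 | selenoxide of F4 | C=C1C(=O)C([Se](=O)c4ccccc4)[C@H]2C(=C)CC[C@@H]3[C@H](OC(=O)[C@H]3C)[C@H]21
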